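**Retrosynthetic overview**
1. The target comes from global desilylation of a tris-silylated isoflavan. Rings A (resorcinol) and B (3-methoxycatechol) are bought as arenes. The C5' 1,1-dimethylallyl group comes from an aromatic Claisen shift of the 4'-O-prenyl ether, done before the fragments are joined.
2. Key disconnection: C4-C4a of pyran ring C, taken together with a retro-1,2-shift of ring B from C3 back to C4. This unfolds the isoflavan to an open-chain (R)-1-aryloxy-3-arylpropan-2-ol.
3. Enabling feature: C1' of ring B is ortho to the 2'-OMe and para to the 4'-oxygen, so ring B can bridge C3 and C4 as a phenonium ion. C4a of ring A is ortho to O1 and para to O7, so it is the best carbon nucleophile within reach. C3 lies between two CH2 groups, so C2-C3-C4 maps onto glycidol.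
4. The open-chain carbinol comes from the ring B aryllithium and the (R)-glycidyl ether of mono-silylated resorcinol. The stereocentre is taken from (S)-glycidol.
5. Ring order: A and B are present from the start. Ring C is the only ring formed, and it forms last, in the key step.

Key step: step 8

Remark: isoflavan numbering is used (O1, C2, C3, C4, C4a to C8a for rings C and A; primed numbers for ring B). The single stereocentre C3 of the target SMILES reads as (R).

**Step 1**
Reactants: 1 3-methoxycatechol; 2 prenyl bromide
Product: 3 2-methoxy-6-(3-methylbut-2-enyloxy)phenol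
Conditions: K2CO3 (1 equiv), acetone, argon, rt to 40 °C
Reagents that add atoms: none
Why: Williamson ether synthesis, in which one equivalent of base and bromide should alkylate the outer hydroxyl in preference to the inner one, which is flanked on both sides (the same preference turns pyrogallol into its 1,3-diethers); no stereocentre is formed.

**Step 2**
Reactants: 3 2-methoxy-6-(3-methylbut-2-enyloxy)phenol
Product: 5 3-methoxy-6-(2-methylbut-3-en-2-yl)benzene-1,2-diol, via ortho-dienone 4 (not isolated)
Conditions: PhNEt2, 190 °C, sealed tube, argon, short heating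
Reagents that add atoms: none
Why: Aromatic Claisen rearrangement, in which the [3,3] shift carries the tertiary allyl terminus to the only free ortho position and enolisation of 4 restores the arene, while short heating in a basic solvent limits the Cope shift to the para position and the abnormal Claisen pathway.

**Step 3**
Reactants: 5 3-methoxy-6-(2-methylbut-3-en-2-yl)benzene-1,2-diol
Product: 6 1,2-bis(tert-butyldimethylsilyloxy)-3-methoxy-6-(2-methylbut-3-en-2-yl)benzene
Conditions: TBSOTf, 2,6-lutidine, CH2Cl2, 0 °C to rt
Reagents that add atoms: tert-butyldimethylsilyl triflate, CC(C)(C)[Si](C)(C)OS(=O)(=O)C(F)(F)F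
Why: Phenol silylation with the reactive silyl triflate should also cover the hydroxyl next to the tert-alkyl group, and it gives ethers that survive organolithium and cationic steps and leave with fluoride.

**Step 4**
Reactants: 6 1,2-bis(tert-butyldimethylsilyloxy)-3-methoxy-6-(2-methylbut-3-en-2-yl)benzene
Product: 7 1-bromo-2-methoxy-3,4-bis(tert-butyldimethylsilyloxy)-5-(2-methylbut-3-en-2-yl)benzene
Conditions: NBS, MeCN, 0 °C, dark
Reagents that add atoms: N-bromosuccinimide, O=C1CCC(=O)N1Br
Why: Electrophilic aromatic bromination at the CH that is ortho to OMe and para to a silyloxy group, since the other free CH sits next to the tert-alkyl group and the hindered monosubstituted alkene should react more slowly than the trioxygenated arene.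

**Step 5**
Reactants: 8 resorcinol
Product: 9 3-(triisopropylsilyloxy)phenol
Conditions: TIPSCl (1 equiv), imidazole, resorcinol (3 equiv), DMF, 0 °C to rt
Reagents that add atoms: triisopropylsilyl chloride, CC(C)[Si](Cl)(C(C)C)C(C)C
Why: Statistical monosilylation of a symmetric diol used in excess, with the surplus resorcinol removed by aqueous washing.

**Step 6**
Reactants: 9 3-(triisopropylsilyloxy)phenol; 10 (S)-glycidol
Product: 11 (R)-2-{[3-(triisopropylsilyloxy)phenoxy]methyl}oxirane
Conditions: PPh3, DIAD, THF, 0 °C to rt
Reagents that add atoms: none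
Why: Mitsunobu etherification, in which the phenol displaces the activated primary hydroxyl of 10 at CH2 without breaking a bond to the stereocentre, so the spatial arrangement of (S)-glycidol is kept (the descriptor becomes R only because priorities change) and the neutral medium spares the silyl ether and the epoxide.

**Step 7**
Reactants: 7 1-bromo-2-methoxy-3,4-bis(tert-butyldimethylsilyloxy)-5-(2-methylbut-3-en-2-yl)benzene; 11 (R)-2-{[3-(triisopropylsilyloxy)phenoxy]methyl}oxirane
Product: 13 (2R)-1-[3,4-bis(tert-butyldimethylsilyloxy)-2-methoxy-5-(2-methylbut-3-en-2-yl)phenyl]-3-[3-(triisopropylsilyloxy)phenoxy]propan-2-ol, via aryllithium 12 (not isolated)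
Conditions: n-BuLi, THF, -78 °C; then 11, BF3·OEt2, -78 °C; aq. NaHCO3
Reagents that add atoms: n-butyllithium, [Li]CCCC (its lithium stands in 12 only)
Why: Bromine-lithium exchange followed by BF3-assisted SN2 opening of the terminal epoxide at its unsubstituted carbon, which leaves the C-O bond at the stereocentre intact and carries the (R) configuration of 11 into the carbinol carbon of 13.

**Step 8**
Reactants: 13 (2R)-1-[3,4-bis(tert-butyldimethylsilyloxy)-2-methoxy-5-(2-methylbut-3-en-2-yl)phenyl]-3-[3-(triisopropylsilyloxy)phenoxy]propan-2-ol
Product: 16 (3R)-2'-methoxy-3',4'-bis(tert-butyldimethylsilyloxy)-7-(triisopropylsilyloxy)-5'-(2-methylbut-3-en-2-yl)isoflavan, via secondary triflate 14 (not isolated), via phenonium triflate 15 (not isolated)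
Conditions: Tf2O, 2,6-di-tert-butyl-4-methylpyridine, CH2Cl2 (high dilution), -78 °C to 0 °C
Reagents that add atoms: trifluoromethanesulfonic anhydride, O=S(=O)(C(F)(F)F)OS(=O)(=O)C(F)(F)F (its triflyl group stands in 14 and 15 only)
Why: Proposed new method: the carbinol is triflated in situ to 14, ring B displaces the triflate from the rear through its ipso carbon C1' (Ar1-3 neighbouring-group participation, helped by the ortho 2'-OMe and the para 4'-silyloxy group) to give the cyclopropane-bridged phenonium ion 15, ring A opens 15 at the CH2 carbon through C4a to make the C4-C4a bond, and the hindered pyridine removes the proton to rearomatise ring A. The closest known reaction types are the stereospecific Friedel-Crafts arylation of beta-aryl alcohols and sulfonates by way of phenonium ions and the six-ring Friedel-Crafts cycloalkylation of 3-aryloxypropyl electrophiles to chromans; new is their merger in one substrate, so that a 1,2-aryl shift of the kind that marks isoflavonoid biosynthesis (new C3-C1' bond) and the closure of the pyran ring happen in one flask. Ring C, the only ring closed, forms in the 6-exo-tet mode (Ar2-6), since the breaking C4-C1' bond of the cyclopropane lies outside the new ring. C3 is the only stereocentre and is controlled by the substrate: it is inverted once when C1' replaces the triflate and is not touched when C4 is attacked, so the (R)-carbinol gives the (3R)-isoflavan (same letter because the aryl group ranks below CH2O), and return of triflate to either cyclopropane carbon cannot scramble it. Two selectivities are needed: opening at CH2 instead of at C3, secured by the kinetic preference of Friedel-Crafts closures for six- over five-membered rings, the lower substitution of C4 and the electron-withdrawing aryloxymethyl group on C3, and attack through C4a instead of C8, secured by C4a being para to O7 and by the bulky triisopropylsilyl group that shields C8 between the two oxygens. Because triflate and the base are non-nucleophilic, participation by the 2'-methoxy oxygen and ion-pair return stay reversible, and only the C-C bond formation is irreversible.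

**Step 9**
Reactants: 16 (3R)-2'-methoxy-3',4'-bis(tert-butyldimethylsilyloxy)-7-(triisopropylsilyloxy)-5'-(2-methylbut-3-en-2-yl)isoflavan
Product: 17 (3R)-7,3',4'-trihydroxy-2'-methoxy-5'-(2-methylbut-3-en-2-yl)isoflavan (CNP0167796.1)
Conditions: TBAF, AcOH, degassed THF, 0 °C to rt
Reagents that add atoms: none
Why: Fluoride-induced cleavage of all three aryl silyl ethers, with the acetic acid buffer keeping the catechol protonated and safe from air oxidation, while the vinyl group, the methyl ether and C3 are not affected.

**Compound list**
1 | 3-methoxycatechol (3-methoxybenzene-1,2-diol) | COc1cccc(O)c1O | starting material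
2 | prenyl bromide (1-bromo-3-methylbut-2-ene) | CC(C)=CCBr | starting material
3 | 2-methoxy-6-(3-methylbut-2-enyloxy)phenol | COc1cccc(OCC=C(C)C)c1O | intermediate
4 | ortho-dienone, 2-hydroxy-3-methoxy-6-(2-methylbut-3-en-2-yl)cyclohexa-2,4-dien-1-one, racemic, not isolated | COC1=C(O)C(=O)C(C(C)(C)C=C)C=C1 | intermediate
5 | 3-methoxy-6-(2-methylbut-3-en-2-yl)benzene-1,2-diol | COc1ccc(C(C)(C)C=C)c(O)c1O | intermediate
6 | 1,2-bis(tert-butyldimethylsilyloxy)-3-methoxy-6-(2-methylbut-3-en-2-yl)benzene | COc1ccc(C(C)(C)C=C)c(O[Si](C)(C)C(C)(C)C)c1O[Si](C)(C)C(C)(C)C | intermediate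
7 | 1-bromo-2-methoxy-3,4-bis(tert-butyldimethylsilyloxy)-5-(2-methylbut-3-en-2-yl)benzene | COc1c(Br)cc(C(C)(C)C=C)c(O[Si](C)(C)C(C)(C)C)c1O[Si](C)(C)C(C)(C)C | intermediate
8 | resorcinol | Oc1cccc(O)c1 | starting material
9 | 3-(triisopropylsilyloxy)phenol | CC(C)[Si](Oc1cccc(O)c1)(C(C)C)C(C)C | intermediate
10 | (S)-glycidol | OC[C@H]1CO1 | starting material
11 | (R)-2-{[3-(triisopropylsilyloxy)phenoxy]methyl}oxirane | CC(C)[Si](Oc1cccc(OC[C@H]2CO2)c1)(C(C)C)C(C)C | intermediate
12 | aryllithium of ring B, [2-methoxy-3,4-bis(tert-butyldimethylsilyloxy)-5-(2-methylbut-3-en-2-yl)phenyl]lithium, not isolated | COc1c([Li])cc(C(C)(C)C=C)c(O[Si](C)(C)C(C)(C)C)c1O[Si](C)(C)C(C)(C)C | intermediate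
13 | (2R)-1-[3,4-bis(tert-butyldimethylsilyloxy)-2-methoxy-5-(2-methylbut-3-en-2-yl)phenyl]-3-[3-(triisopropylsilyloxy)phenoxy]propan-2-ol | CC(C)[Si](Oc1cccc(OC[C@H](O)Cc2cc(C(C)(C)C=C)c(O[Si](C)(C)C(C)(C)C)c(O[Si](C)(C)C(C)(C)C)c2OC)c1)(C(C)C)C(C)C | intermediate
14 | (R)-secondary triflate of 13, not isolated | CC(C)[Si](Oc1cccc(OC[C@H](OS(=O)(=O)C(F)(F)F)Cc2cc(C(C)(C)C=C)c(O[Si](C)(C)C(C)(C)C)c(O[Si](C)(C)C(C)(C)C)c2OC)c1)(C(C)C)C(C)C | intermediate
15 | phenonium triflate: cyclopropane built from C3, C4 and C1' of ring B, C3 (R), both orientations at the spiro carbon, drawn as the 4'-oxocarbenium form, not isolated | CC(C)[Si](Oc1cccc(OC[C@@H]2CC23C=C(C(C)(C)C=C)C(=[O+][Si](C)(C)C(C)(C)C)C(O[Si](C)(C)C(C)(C)C)=C3OC)c1)(C(C)C)C(C)C.[O-]S(=O)(=O)C(F)(F)F | intermediate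
16 | (3R)-2'-methoxy-3',4'-bis(tert-butyldimethylsilyloxy)-7-(triisopropylsilyloxy)-5'-(2-methylbut-3-en-2-yl)isoflavan | C=CC(C)(C)c1cc([C@@H]2COc3cc(O[Si](C(C)C)(C(C)C)C(C)C)ccc3C2)c(OC)c(O[Si](C)(C)C(C)(C)C)c1O[Si](C)(C)C(C)(C)C | intermediate
17 | (3R)-7,3',4'-trihydroxy-2'-methoxy-5'-(2-methylbut-3-en-2-yl)isoflavan | C=CC(C)(C)c1cc([C@@H]2COc3cc(O)ccc3C2)c(OC)c(O)c1O | target

**Total step count:** 9. **Longest linear sequence:** 7 (steps 1, 2, 3, 4, 7, 8, 9).

**Steps most likely to fail**

First, step 8 (the proposed new method).
- What may go wrong:
  - opening of the phenonium ion at its substituted carbon, or direct attack of ring A on the triflate carbon, either of which closes a five-membered ring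
  - a hydride shift to a benzylic cation, followed by closure into the 4-aryl series
  - elimination of triflic acid
  - loss of the 4'-silyl group from the cation
  - irreversible demethylation after participation of the 2'-methoxy oxygen
- The fallback uses known chemistry and reverses the order, closing the ring first and adding the aryl group second. It sets out from 11 and comes back at 16.
- The electron-rich aryl glycidyl ether 11 is cyclised by the known 6-endo epoxide-arene Friedel-Crafts closure in hot hexafluoroisopropanol. This forms the same C4-C4a bond without touching the stereocentre and gives (3R)-7-(triisopropylsilyloxy)chroman-3-ol F1.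
- TsCl in pyridine converts it into (3R)-7-(triisopropylsilyloxy)chroman-3-yl 4-methylbenzenesulfonate F2.
- Aryllithium 12 and CuI (half an equivalent) in Et2O give lithium bis[2-methoxy-3,4-bis(tert-butyldimethylsilyloxy)-5-(2-methylbut-3-en-2-yl)phenyl]cuprate F3. This displaces the secondary tosylate in an SN2 reaction with inversion and delivers 16 with the (3R) configuration.

Second, step 2.
- What may go wrong: onward Cope migration of the allyl unit to the para position, abnormal Claisen isomerisation of the side chain, thermal loss of the prenyl group, or addition of the new phenol to the vinyl group.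
- The fallback replaces the sigmatropic shift by a cross-coupling. It sets out from 1, comes back at 5, and also makes step 1 unnecessary.
- MOMCl and i-Pr2NEt give 1-methoxy-2,3-bis(methoxymethoxy)benzene F4.
- Directed ortho-lithiation with n-BuLi goes next to the outer methoxymethoxy group, which directs more strongly than OMe. A quench with 1,2-dibromoethane gives 1-bromo-4-methoxy-2,3-bis(methoxymethoxy)benzene F5.
- A branched-selective Suzuki-Miyaura coupling with prenylboronic acid pinacol ester (Pd(OAc)2, bulky biarylphosphine ligand, K3PO4, THF/water) gives 1-methoxy-2,3-bis(methoxymethoxy)-4-(2-methylbut-3-en-2-yl)benzene F6.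
- Mild methanolysis (catalytic HCl, MeOH) releases 5.

Third, step 4.
- What may go wrong: addition of electrophilic bromine to the vinyl group, or sluggish ring bromination because both silyloxy groups are twisted out of conjugation.
- The fallback drops the halogen altogether. It sets out from 6 and comes back at 12.
- Directed ortho-metalation with s-BuLi and TMEDA in THF at low temperature lithiates the only ring CH that lies next to a coordinating group (the methoxy group). The aryllithium 12 so formed enters step 7 directly. No new compound arises (none F0).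

**Further compounds**
F1 | step 8 | (3R)-7-(triisopropylsilyloxy)chroman-3-ol | O[C@H]1COc2cc(O[Si](C(C)C)(C(C)C)C(C)C)ccc2C1
F2 | step 8 | (3R)-7-(triisopropylsilyloxy)chroman-3-yl 4-methylbenzenesulfonate | Cc1ccc(S(=O)(=O)O[C@H]2COc3cc(O[Si](C(C)C)(C(C)C)C(C)C)ccc3C2)cc1
F3 | step 8 | lithium bis[2-methoxy-3,4-bis(tert-butyldimethylsilyloxy)-5-(2-methylbut-3-en-2-yl)phenyl]cuprate | [Li+].COc1c([Cu-]c2cc(C(C)(C)C=C)c(O[Si](C)(C)C(C)(C)C)c(O[Si](C)(C)C(C)(C)C)c2OC)cc(C(C)(C)C=C)c(O[Si](C)(C)C(C)(C)C)c1O[Si](C)(C)C(C)(C)C
F4 | step 2 | 1-methoxy-2,3-bis(methoxymethoxy)benzene | COCOc1cccc(OC)c1OCOC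
F5 | step 2 | 1-bromo-4-methoxy-2,3-bis(methoxymethoxy)benzene | COCOc1c(Br)ccc(OC)c1OCOC
F6 | step 2 | 1-methoxy-2,3-bis(methoxymethoxy)-4-(2-methylbut-3-en-2-yl)benzene | COCOc1c(C(C)(C)C=C)ccc(OC)c1OCOC
F0 | step 4 | none | none
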